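## Structural features

The target is a (2S)-flavanone: a chroman-4-one (ring C: O1, C2, C3, C4, C4a, C8a) fused to benzene ring A, with a 4-hydroxyphenyl ring B on C2. Ring A is pentasubstituted: C4a carries the C4 ketone, C8a the ring oxygen O1, C7 a free hydroxyl flanked by 3-methylbut-2-enyl (prenyl) groups on C6 and C8, and only C5 bears hydrogen. C2 is the only stereocenter; it is benzylic, bonded to O1, and β to the C4 carbonyl. That position is configurationally fragile: base opens ring C by retro-oxa-Michael (E1cB) to the 2'-hydroxychalcone, and under basic conditions a free 4'-hydroxyl assists C2–O1 cleavage through a quinone methide. The two trisubstituted prenyl olefins ortho to the C7 phenol cyclise onto that oxygen under acid or electrophilic metal activation and are lost on hydrogenation, which excludes strong acid and hydrogenolytic protecting groups. The real difficulty is therefore twofold: forming C2 enantioselectively and late without later erosion, and placing two identical C5 chains on both sides of the C7 oxygen without regiochemical ambiguity. The key step exploits the fact that C2 is the β-carbon of the C2=C3–C4=O enone of the corresponding chromone: the C2–C1' bond that joins ring B to the bicycle and the C2 configuration are created together by a catalyst-controlled enantioselective 1,4-arylation of an achiral, fully decorated 7-silyloxy-6,8-diprenylchromone.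

## Logic of the disconnections

**12 ⇒ 11.** The O7–Si and O4'–Si bonds are cut. Both phenols are masked during the key step: a free O7–H would deactivate the enone as its phenoxide and invite metal-mediated cyclisation onto the prenyl groups, and a free O4'–H would open the quinone-methide racemisation channel. There is no skeletal gain. The demand is a single global unmasking under buffered conditions that are neither basic enough to open ring C nor acidic enough to cyclise a prenyl group.

**11 ⇒ 9 + 10.** The C2–C1' bond is cut; this is the key disconnection. It removes the only stereocenter and divides the molecule into a planar achiral chromone 9 and a commercial arylboron reagent 10. The forward step must be 1,4-selective, irreversible and base-free, must deliver the aryl group to the Re face of C2 (O1 > C3 > H), and must ignore the two prenyl olefins.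

**9 ⇒ 8.** The O7–Si bond is cut. This is a simple masking of the hindered, acidic phenol; the demand is silylation between two ortho chains.

**8 ⇒ 7.** The terminal C=C bonds of both prenyl groups are cut, so each prenyl becomes an allyl group. Allyl groups can be delivered to arene carbons ortho to oxygen by sigmatropy with no normal/reverse-prenyl ambiguity. The forward double olefin cross-metathesis must go to completion at both sites without double-bond migration and must leave the chromone C2=C3 bond untouched.

**7 ⇒ 5.** The C6–allyl bond is cut and reconnected as an O7–allyl ether, via 6. The forward [3,3] shift can only end at C6 because C8 is occupied and the para position C4a is quaternary.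

**5 ⇒ 4.** The O7–C(allyl) bond is cut; this is an ordinary phenol alkylation.

**4 ⇒ 2.** The C8–allyl bond is cut and reconnected as an O7–allyl ether, via 3. The first [3,3] shift should favour C8, but the sequence is regioconvergent: whichever ortho position is filled first, the second cycle fills the other.

**2 ⇒ 1.** The O7–C(allyl) bond is cut, which leads to the commercial hydroxychromone 1.

## Other disconnections considered

Alternative 1: Cut O1–C2 (closure of ring C) and, one step further back, the C3=Cβ bond by aldol condensation. This is the route that comes to mind first. Ketone A1 and aldehyde A2 would give chalcone A3 by Claisen–Schmidt condensation, and the key step would be an enantioselective 6-endo-trig intramolecular oxa-Michael addition of the 2'-hydroxyl of A3. The chosen plan is preferred on three grounds. The cyclisation is an E1cB-reversible equilibrium under the same acid or base catalysts that promote it, so kinetic enantioselectivity is exposed to thermodynamic erosion, and for a chalcone without a 6'-hydroxyl such as A3 the closed form is only modestly favoured. High selectivity in this manifold generally calls for an extra activating ester at C3 and a later decarboxylation. A1 needs the same ortho-functionalisation work as the chromone, while A3 must carry three phenols through a strongly basic condensation. The chosen C–C bond formation is irreversible and base-free.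

Alternative 2: Cut three bonds of ring A: C8–C8a, C6–C7 and C4a–C8a. The forward key step would be a strain-release benzannulation of cyclobutenone A4 with siloxyalkyne A5 (4π ring opening to a vinylketene, [2+2] cycloaddition, second 4π opening, 6π closure, tautomerisation; Danheiser benzannulation). It would give the resorcinol monosilyl ether A6 with both prenyl groups and both oxygens placed regiospecifically in one operation. The chosen plan is preferred because A4 and A5 each need several steps. A6 would still lack the C4 carbon at C4a, and its introduction by Friedel–Crafts or Fries chemistry uses Lewis acids that prenyl groups next to a phenol do not tolerate. The cascade also leaves C2 and ring C untouched, so the route would be longer and would still need a separate stereodefining step.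

Alternative 3: Cut C3–C4. The forward key step would be a Rh(I)-catalysed enantioselective intramolecular hydroacylation of the aryl 1-arylvinyl ether aldehyde A7: oxidative addition into the formyl C–H bond, hydride transfer to C2 (which would set the stereocenter), and reductive elimination to form C3–C4 in an endo ring closure. The chosen plan is preferred because six-membered ketone formation through a seven-membered acyl-rhodacycle has to compete with decarbonylation. A7 contains an acid-labile enol ether that would have to be made by ester methylenation in the presence of a masked aldehyde. Enantiofacial hydride delivery to a 1,1-disubstituted enol ether in this ring size would be an untested demand. Several uncertain elements would be accepted with no saving in steps.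

Key step: step 7

Assumption (stereochemical sense): the facial preference of pyridine-oxazoline Pd(II) catalysts with cyclic enones is taken to carry over to the chromone, which calls for the (R)-ligand to reach 2S. The sense is to be verified on the first run, and the (S)-ligand used if it is reversed.

Assumption (supply): compounds 1 and 10 are purchased.

## Route

Step 1
Reactants: 1 7-hydroxy-4H-chromen-4-one
Product: 2 7-(prop-2-en-1-yloxy)-4H-chromen-4-one
Conditions: allyl bromide (1.2 equiv), K2CO3 (1.5 equiv), acetone, reflux
Reagents that add atoms: allyl bromide, C=CCBr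
Why: Williamson etherification of an acidic vinylogous-acid phenol; anhydrous carbonate should avoid the hydroxide-induced opening of the pyranone ring.

Step 2
Reactants: 2 7-(prop-2-en-1-yloxy)-4H-chromen-4-one
Product: 4 7-hydroxy-8-(prop-2-en-1-yl)-4H-chromen-4-one, via 8-allyl-8H-chromene-4,7-dione 3 (not isolated)
Conditions: PhNEt2, 200 °C, Ar, sealed tube
Reagents that add atoms: none
Why: Aromatic Claisen [3,3] rearrangement through a chair transition state to ortho-dienone 3, which tautomerises to phenol 4; C8 should be favoured because the C7–C8 bond has the higher double-bond character in the fused system, and migration to the other ortho position would be harmless because the next cycle fills whichever ortho site remains.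

Step 3
Reactants: 4 7-hydroxy-8-(prop-2-en-1-yl)-4H-chromen-4-one
Product: 5 8-(prop-2-en-1-yl)-7-(prop-2-en-1-yloxy)-4H-chromen-4-one
Conditions: allyl bromide (1.3 equiv), K2CO3 (1.5 equiv), acetone, reflux
Reagents that add atoms: allyl bromide, C=CCBr
Why: Williamson etherification; the phenol is acidic enough to be alkylated cleanly despite one ortho substituent.

Step 4
Reactants: 5 8-(prop-2-en-1-yl)-7-(prop-2-en-1-yloxy)-4H-chromen-4-one
Product: 7 7-hydroxy-6,8-di(prop-2-en-1-yl)-4H-chromen-4-one, via 6,8-diallyl-6H-chromene-4,7-dione 6 (not isolated)
Conditions: PhNEt2, 200–210 °C, Ar, sealed tube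
Reagents that add atoms: none
Why: Second aromatic Claisen rearrangement; with C8 substituted and the para position C4a quaternary, only migration to C6 can end in rearomatisation (dienone 6, then tautomerisation), so the 6,8-pattern is fixed by the substrate.

Step 5
Reactants: 7 7-hydroxy-6,8-di(prop-2-en-1-yl)-4H-chromen-4-one
Product: 8 7-hydroxy-6,8-bis(3-methylbut-2-en-1-yl)-4H-chromen-4-one
Conditions: 2-methyl-2-butene (large excess), (H2IMes)(PCy3)Cl2Ru=CHPh (5 mol %), CH2Cl2, 40 °C, sealed tube
Reagents that add atoms: 2-methyl-2-butene, CC=C(C)C
Why: Double olefin cross-metathesis of two terminal allyl groups with an excess of a trisubstituted olefin, a standard allyl-to-prenyl conversion on ortho-allylphenols; volatile propene drives the exchange, and the electron-poor, oxygen-substituted endocyclic C2=C3 bond of the chromone should not engage the Ru carbene.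

Step 6
Reactants: 8 7-hydroxy-6,8-bis(3-methylbut-2-en-1-yl)-4H-chromen-4-one
Product: 9 7-[tert-butyl(dimethyl)silyl]oxy-6,8-bis(3-methylbut-2-en-1-yl)-4H-chromen-4-one
Conditions: TBSCl (1.5 equiv), imidazole (3 equiv), DMF, rt to 40 °C
Reagents that add atoms: tert-butyldimethylsilyl chloride, CC(C)(C)[Si](C)(C)Cl
Why: Imidazole-promoted O-silylation of an acidic phenol; the two ortho chains slow the reaction but should also shield the resulting aryl silyl ether against hydrolysis in the next step.

Step 7
Reactants: 9 7-[tert-butyl(dimethyl)silyl]oxy-6,8-bis(3-methylbut-2-en-1-yl)-4H-chromen-4-one, 10 [4-[tert-butyl(dimethyl)silyl]oxyphenyl]boronic acid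
Product: 11 (2S)-7-[tert-butyl(dimethyl)silyl]oxy-2-[4-[tert-butyl(dimethyl)silyl]oxyphenyl]-6,8-bis(3-methylbut-2-en-1-yl)-2,3-dihydro-4H-chromen-4-one
Conditions: 10 (2 equiv), Pd(OCOCF3)2 (5 mol %), (R)-t-BuPyOX (6 mol %), NH4PF6 (30 mol %), H2O (5 equiv), ClCH2CH2Cl, 60 °C, air
Reagents that add atoms: none
Why: Pd(II)-catalysed enantioselective conjugate addition of an arylboronic acid to a chromone, the Pd(II) counterpart of the Hayashi–Miyaura 1,4-addition and a known reaction type for chromones. The cationic pyridine-oxazoline Pd(II) centre undergoes transmetalation with 10, the C2=C3 bond of 9 coordinates, and syn migratory insertion forms C2–C1' and a C3-bound Pd enolate that tautomerises to the O-bound form and is protonated by water, releasing 11 and regenerating Pd(II) without a change of oxidation state. No ring is closed; the step joins ring B to the preformed bicycle. The only new stereocenter, C2, is set under catalyst control in the insertion step: the tert-butyl group of the (R)-ligand blocks one quadrant so that the aryl group should be delivered to the Re face of C2 (O1 > C3 > H), which corresponds to 2S. The step needs 1,4- rather than 1,2-addition, protonolysis rather than β-hydride elimination to the flavone, and selectivity for the enone over the two prenyl olefins; the chelated cationic catalyst inserts only the polarised enone C=C bond, trisubstituted unactivated olefins bind it poorly, and water at 60 °C should make enolate protonolysis fast. The O7 silyl ether prevents phenoxide formation, which would switch off the acceptor and open a Wacker-type cyclisation onto the C6 and C8 prenyl groups, and the O4' silyl ether closes the quinone-methide pathway in the product. Because the medium contains no base and the C–C bond formation is irreversible, the C2 configuration should not erode by retro-oxa-Michael opening.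

Step 8
Reactants: 11 (2S)-7-[tert-butyl(dimethyl)silyl]oxy-2-[4-[tert-butyl(dimethyl)silyl]oxyphenyl]-6,8-bis(3-methylbut-2-en-1-yl)-2,3-dihydro-4H-chromen-4-one
Product: 12 (2S)-7-hydroxy-2-(4-hydroxyphenyl)-6,8-bis(3-methylbut-2-en-1-yl)-2,3-dihydro-4H-chromen-4-one
Conditions: Bu4NF (2.5 equiv), AcOH (3 equiv), THF, 0 °C to rt
Reagents that add atoms: none
Why: Fluoride-induced cleavage of both aryl silyl ethers; the acetic acid buffer keeps the liberated phenols protonated, so neither retro-oxa-Michael nor quinone-methide opening at C2 should occur, and the medium is far too weakly acidic to cyclise a prenyl group onto O7.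

## Compound list

1 | 7-hydroxy-4H-chromen-4-one | O=c1ccoc2cc(O)ccc12 | starting material
2 | 7-(prop-2-en-1-yloxy)-4H-chromen-4-one | O=c1ccoc2cc(OCC=C)ccc12 | intermediate
3 | 8-(prop-2-en-1-yl)-8H-chromene-4,7-dione | C=CCC1C(=O)C=CC2=C1OC=CC2=O | intermediate (not isolated)
4 | 7-hydroxy-8-(prop-2-en-1-yl)-4H-chromen-4-one | O=c1ccoc2c(CC=C)c(O)ccc12 | intermediate
5 | 8-(prop-2-en-1-yl)-7-(prop-2-en-1-yloxy)-4H-chromen-4-one | O=c1ccoc2c(CC=C)c(OCC=C)ccc12 | intermediate
6 | 6,8-di(prop-2-en-1-yl)-6H-chromene-4,7-dione | C=CCC1C=C2C(=O)C=COC2=C(CC=C)C1=O | intermediate (not isolated)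
7 | 7-hydroxy-6,8-di(prop-2-en-1-yl)-4H-chromen-4-one | O=c1ccoc2c(CC=C)c(O)c(CC=C)cc12 | intermediate
8 | 7-hydroxy-6,8-bis(3-methylbut-2-en-1-yl)-4H-chromen-4-one | O=c1ccoc2c(CC=C(C)C)c(O)c(CC=C(C)C)cc12 | intermediate
9 | 7-[tert-butyl(dimethyl)silyl]oxy-6,8-bis(3-methylbut-2-en-1-yl)-4H-chromen-4-one | O=c1ccoc2c(CC=C(C)C)c(O[Si](C)(C)C(C)(C)C)c(CC=C(C)C)cc12 | intermediate
10 | [4-[tert-butyl(dimethyl)silyl]oxyphenyl]boronic acid | OB(O)c1ccc(O[Si](C)(C)C(C)(C)C)cc1 | starting material
11 | (2S)-7-[tert-butyl(dimethyl)silyl]oxy-2-[4-[tert-butyl(dimethyl)silyl]oxyphenyl]-6,8-bis(3-methylbut-2-en-1-yl)-2,3-dihydro-4H-chromen-4-one | CC(C)=CCc1cc2c(c(CC=C(C)C)c1O[Si](C)(C)C(C)(C)C)O[C@H](c1ccc(O[Si](C)(C)C(C)(C)C)cc1)CC2=O | intermediate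
12 | (2S)-7-hydroxy-2-(4-hydroxyphenyl)-6,8-bis(3-methylbut-2-en-1-yl)-2,3-dihydro-4H-chromen-4-one | CC(C)=CCc1cc2c(c(CC=C(C)C)c1O)O[C@H](c1ccc(O)cc1)CC2=O | target

## Step count and least certain steps

Total step count: 8. Longest linear sequence: 8 steps (1 to 12); compound 10 enters as a purchased partner in step 7.

**Step 7 (key step).** The most likely failures are as follows:
- Low turnover, because the 7-silyloxy group donates into the enone and makes C2 a weak acceptor.
- Consumption of the electron-rich boronic acid by protodeboronation or oxidative homocoupling.
- Insufficient or reversed facial discrimination.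
- Partial loss of a silyl group, followed by Pd(II) engagement of the prenyl olefins.

Fallback (ring C closed at O1–C2 instead; known chemistry): it sets out from 8 and comes back at 12. Hydroxide opening of the pyranone ring of 8 (aq. NaOH, EtOH, reflux; C2 leaves as formate) should give 1-[2,4-dihydroxy-3,5-bis(3-methylbut-2-en-1-yl)phenyl]ethan-1-one F1. Claisen–Schmidt condensation of F1 with 4-hydroxybenzaldehyde (KOH, EtOH–H2O, rt) should give (E)-1-[2,4-dihydroxy-3,5-bis(3-methylbut-2-en-1-yl)phenyl]-3-(4-hydroxyphenyl)prop-2-en-1-one F2. Oxa-Michael cyclisation (NaOAc, EtOH, reflux) should give racemic 7-hydroxy-2-(4-hydroxyphenyl)-6,8-bis(3-methylbut-2-en-1-yl)-2,3-dihydro-4H-chromen-4-one F3. F3 is resolved by preparative HPLC on a polysaccharide chiral stationary phase, and the (2S)-enantiomer is 12; steps 6 to 8 are then not needed.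

**Step 5 (double cross-metathesis).** The most likely failures are incomplete exchange at one of the two allyl groups, double-bond migration into conjugation with the arene promoted by Ru hydride species, and catalyst deactivation by the free phenol.

Fallback (prenyl groups introduced directly by cross-coupling): it sets out from 1 and comes back at 9, bypassing steps 1 to 6. Electrophilic iodination of both positions ortho to the hydroxyl (N-iodosuccinimide, 2.2 equiv, cat. CF3CO2H, MeCN) should give 7-hydroxy-6,8-diiodo-4H-chromen-4-one F4. Silylation (TBSCl, imidazole, DMF) should give 7-[tert-butyl(dimethyl)silyl]oxy-6,8-diiodo-4H-chromen-4-one F5. Double Stille coupling of F5 with tributyl(3-methylbut-2-en-1-yl)stannane (Pd(PPh3)4, DMF, 90 °C) should give 9.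

**Step 8 (global unmasking).** The most likely failures are erosion of the C2 configuration by reversible ring opening once both phenols are free, slow cleavage of the hindered O7 silyl ether that tempts harsher conditions, and cyclisation of a prenyl group onto O7 if the medium becomes too acidic.

Fallback (fluoride-free endgame with ester protection and neutral acyl transfer): it sets out from 8 and comes back at 12. Acetylation of 8 (Ac2O, pyridine) should give 4-oxo-6,8-bis(3-methylbut-2-en-1-yl)-4H-chromen-7-yl acetate F6. Conjugate addition of commercial 4-acetoxyphenylboronic acid to F6 under the catalyst system of step 7 should give (2S)-2-(4-acetoxyphenyl)-4-oxo-6,8-bis(3-methylbut-2-en-1-yl)-2,3-dihydro-4H-chromen-7-yl acetate F7. Neutral methanolysis of both aryl acetates of F7 (NH4OAc, MeOH–H2O, rt) should give 12.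

## Further compounds

F1 | step 7 | 1-[2,4-dihydroxy-3,5-bis(3-methylbut-2-en-1-yl)phenyl]ethan-1-one | CC(=O)c1cc(CC=C(C)C)c(O)c(CC=C(C)C)c1O
F2 | step 7 | (E)-1-[2,4-dihydroxy-3,5-bis(3-methylbut-2-en-1-yl)phenyl]-3-(4-hydroxyphenyl)prop-2-en-1-one | O=C(/C=C/c1ccc(O)cc1)c1cc(CC=C(C)C)c(O)c(CC=C(C)C)c1O
F3 | step 7 | racemic 7-hydroxy-2-(4-hydroxyphenyl)-6,8-bis(3-methylbut-2-en-1-yl)-2,3-dihydro-4H-chromen-4-one | CC(C)=CCc1cc2c(c(CC=C(C)C)c1O)OC(c1ccc(O)cc1)CC2=O
F4 | step 5 | 7-hydroxy-6,8-diiodo-4H-chromen-4-one | O=c1ccoc2c(I)c(O)c(I)cc12
F5 | step 5 | 7-[tert-butyl(dimethyl)silyl]oxy-6,8-diiodo-4H-chromen-4-one | O=c1ccoc2c(I)c(O[Si](C)(C)C(C)(C)C)c(I)cc12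
F6 | step 8 | 4-oxo-6,8-bis(3-methylbut-2-en-1-yl)-4H-chromen-7-yl acetate | O=c1ccoc2c(CC=C(C)C)c(OC(C)=O)c(CC=C(C)C)cc12
F7 | step 8 | (2S)-2-(4-acetoxyphenyl)-4-oxo-6,8-bis(3-methylbut-2-en-1-yl)-2,3-dihydro-4H-chromen-7-yl acetate | CC(C)=CCc1cc2c(c(CC=C(C)C)c1OC(C)=O)O[C@H](c1ccc(OC(C)=O)cc1)CC2=O
A1 | alternative 1 | 1-[2,4-dihydroxy-3,5-bis(3-methylbut-2-en-1-yl)phenyl]ethan-1-one | CC(=O)c1cc(CC=C(C)C)c(O)c(CC=C(C)C)c1O
A2 | alternative 1 | 4-hydroxybenzaldehyde | O=Cc1ccc(O)cc1
A3 | alternative 1 | (E)-1-[2,4-dihydroxy-3,5-bis(3-methylbut-2-en-1-yl)phenyl]-3-(4-hydroxyphenyl)prop-2-en-1-one | O=C(/C=C/c1ccc(O)cc1)c1cc(CC=C(C)C)c(O)c(CC=C(C)C)c1O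
A4 | alternative 2 | 2-(3-methylbut-2-en-1-yl)cyclobut-2-en-1-one | O=C1CC=C1CC=C(C)C
A5 | alternative 2 | triisopropyl[(5-methylhex-4-en-1-yn-1-yl)oxy]silane | CC(C)=CCC#CO[Si](C(C)C)(C(C)C)C(C)C
A6 | alternative 2 | 2,4-bis(3-methylbut-2-en-1-yl)-3-[tri(propan-2-yl)silyl]oxyphenol | Oc1ccc(CC=C(C)C)c(O[Si](C(C)C)(C(C)C)C(C)C)c1CC=C(C)C
A7 | alternative 3 | 4-[tert-butyl(dimethyl)silyl]oxy-2-[1-[4-[tert-butyl(dimethyl)silyl]oxyphenyl]ethenoxy]-3,5-bis(3-methylbut-2-en-1-yl)benzaldehyde | O=Cc1cc(CC=C(C)C)c(O[Si](C)(C)C(C)(C)C)c(CC=C(C)C)c1OC(=C)c1ccc(O[Si](C)(C)C(C)(C)C)cc1
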